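## Retrosynthetic overview

1. Target 19 ← removal of both N-Boc groups from the bis-carbamate quinone 18.
2. The quinone ring of 18 ← thermal four-to-six ring expansion of the 4-alkenyl-4-hydroxycyclobutenone 14 (electrocyclic opening, 6π closure, enolization), then Ag2O.
3. Enabling feature: in the quinone ring the contiguous atoms O=C–C(2-prenylated indol-3-yl)=C(OMe)–C=O are the four carbons of a squaric-acid-derived cyclobutenedione. The remaining ring pair C(indol-3-yl)=C(OMe) is a vinyl unit whose methoxy-bearing end carries one hydrogen, lost on aromatization.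
4. 14 ← cis-β-methoxyvinyllithium 13 (from bromide 12) + cyclobutenedione 8. 8 ← indole 4 + squaric dichloride 5, then MeOH and Boc2O. 12 ← aldehyde 9 by Wittig reaction and bromination–dehydrobromination.
5. Ring order: the pyrrole ring of the prenylated indole (step 2), the cyclobutene ring and the second indole purchased, the quinone ring last (step 8).

Key step: step 8

Remark on the chemistry: compounds 3, 5 and 9 are taken as purchasable; carbinol 14 and dienone 16 form as racemates, which does not matter because the target has no stereocenter.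

## Route

Step 1
Reactants: 1 2-methylaniline
Product: 2 2-methyl-N-(trimethylsilyl)aniline
Conditions: n-BuLi (1.05 equiv), THF, −78 → 0 °C; then Me3SiCl, 0 °C → rt; distillation
Reagents that add atoms: chlorotrimethylsilane, C[Si](C)(C)Cl
Why: N-lithiation followed by N-silylation is the standard preparation of the silylated toluidine used in the Smith modification of the Madelung indole synthesis; no stereocenter is formed.

Step 2
Reactants: 2 2-methyl-N-(trimethylsilyl)aniline; 3 methyl 2,2-dimethylbut-3-enoate
Product: 4 2-(2-methylbut-3-en-2-yl)-1H-indole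
Conditions: n-BuLi (2.2 equiv), hexane, reflux; then 3, THF, −78 °C → rt; H2O work-up
Reagents that add atoms: none
Why: The N,C-dianion is acylated at the benzylic carbon by the non-enolizable ester, and the silylamide then condenses onto the new ketone with loss of trimethylsilanolate to close the pyrrole ring (Smith–Madelung indole synthesis), which suits 2-tert-alkylindoles and keeps the 1,1-dimethylallyl group away from acid.

Step 3
Reactants: 4 2-(2-methylbut-3-en-2-yl)-1H-indole; 5 3,4-dichlorocyclobut-3-ene-1,2-dione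
Product: 7 3-methoxy-4-[2-(2-methylbut-3-en-2-yl)-1H-indol-3-yl]cyclobut-3-ene-1,2-dione, via chlorocyclobutenedione 6 (not isolated)
Conditions: 5 (1.0 equiv), Et2O, 0 °C → rt, argon sweep; then MeOH, 0 °C → rt
Reagents that add atoms: methanol, CO
Why: Indole C3 attacks the vinylogous acid chloride in an uncatalysed Friedel–Crafts-type addition–elimination, the deactivated monoadduct 6 should not react a second time, and methanol then displaces the remaining vinylogous acyl chloride to give the squaric ester.

Step 4
Reactants: 7 3-methoxy-4-[2-(2-methylbut-3-en-2-yl)-1H-indol-3-yl]cyclobut-3-ene-1,2-dione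
Product: 8 tert-butyl 3-(2-methoxy-3,4-dioxocyclobut-1-en-1-yl)-2-(2-methylbut-3-en-2-yl)-1H-indole-1-carboxylate
Conditions: Boc2O, DMAP (cat.), MeCN, rt
Reagents that add atoms: di-tert-butyl dicarbonate, CC(C)(C)OC(=O)OC(=O)OC(C)(C)C
Why: DMAP-catalysed N-Boc protection of the acidic, acyl-conjugated indole N–H removes the proton that would quench the organolithium of step 7 and weakens donation from the indole, so that the carbonyl next to the methoxy-bearing carbon remains the more electrophilic one.

Step 5
Reactants: 9 tert-butyl 3-formyl-1H-indole-1-carboxylate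
Product: 10 tert-butyl 3-(2-methoxyethenyl)-1H-indole-1-carboxylate (E/Z mixture)
Conditions: Ph3P(CH2OMe)Cl, NaN(SiMe3)2, THF, 0 °C; then 9, 0 °C → rt
Reagents that add atoms: (methoxymethyl)triphenylphosphonium chloride, COC[P+](c1ccccc1)(c1ccccc1)c1ccccc1.[Cl-]
Why: Wittig methoxymethylenation of the aryl aldehyde with the non-stabilised ylide, generated with an amide base that spares the carbamate, should give the enol ether as an E/Z mixture that converges in step 6.

Step 6
Reactants: 10 tert-butyl 3-(2-methoxyethenyl)-1H-indole-1-carboxylate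
Product: 12 tert-butyl 3-[(Z)-1-bromo-2-methoxyethenyl]-1H-indole-1-carboxylate, via dibromide 11 (not isolated)
Conditions: Br2 (1.0 equiv), CH2Cl2, −78 °C; then i-Pr2NEt, −78 °C → rt; filtration of the ammonium salt, chromatography
Reagents that add atoms: bromine, BrBr
Why: Bromine adds across the electron-rich enol ether, and the amine then removes the acidic benzylic hydrogen with loss of the labile α-bromo ether bromide (bromination–dehydrobromination of an enol ether, as used for cis-2-alkoxyvinyl bromides), which should favour the isomer with bromine cis to methoxy.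

Step 7
Reactants: 12 tert-butyl 3-[(Z)-1-bromo-2-methoxyethenyl]-1H-indole-1-carboxylate; 8 tert-butyl 3-(2-methoxy-3,4-dioxocyclobut-1-en-1-yl)-2-(2-methylbut-3-en-2-yl)-1H-indole-1-carboxylate
Product: 14 racemic tert-butyl 3-{3-[(Z)-1-(1-(tert-butoxycarbonyl)-1H-indol-3-yl)-2-methoxyethenyl]-3-hydroxy-2-methoxy-4-oxocyclobut-1-en-1-yl}-2-(2-methylbut-3-en-2-yl)-1H-indole-1-carboxylate, via vinyllithium 13 (not isolated)
Conditions: 12, t-BuLi (2.0 equiv), THF/Et2O, −100 → −78 °C; cannulation into 8, THF, −78 °C; AcOH, −78 °C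
Reagents that add atoms: none
Why: Bromine–lithium exchange should give the oxygen-chelated cis-β-methoxyvinyllithium, which adds 1,2 to the ketone-like carbonyl of 8 (the one attached to the methoxy-bearing ring carbon) because the other carbonyl is a deactivated vinylogous ester (regioselective organolithium addition to a 3-alkoxy-4-arylcyclobutenedione); the carbinol stereocenter forms as a racemate and is erased in step 8.

Step 8
Reactants: 14 racemic 4-alkenyl-4-hydroxycyclobutenone (full name in step 7)
Product: 18 tert-butyl 3-[4-(1-(tert-butoxycarbonyl)-1H-indol-3-yl)-2,5-dimethoxy-3,6-dioxocyclohexa-1,4-dien-1-yl]-2-(2-methylbut-3-en-2-yl)-1H-indole-1-carboxylate, via dienylketene 15 (not isolated), via cyclohexadienone 16 (not isolated), via hydroquinone 17 (not isolated)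
Conditions: toluene, 110 °C, argon; then Ag2O, rt
Reagents that add atoms: none
Why: Heating should open the cyclobutenone by conrotatory 4π cleavage of the bond between the carbonyl carbon and the carbinol carbon, with the hydroxyl rotating outward so that the alkenyl group sits on the ketene side of dienylketene 15. Thermal disrotatory 6π electrocyclization then joins the ketene carbon to the hydrogen- and methoxy-bearing vinyl terminus, so the six-membered carbocycle is closed by pericyclic C–C bond formation to give dienone 16. Enolization of its single ring hydrogen gives the hexasubstituted hydroquinone 17, and Ag2O removes two hydrogens to give the quinone. The closest known reaction type is the thermal ring expansion of 4-alkenyl-4-hydroxycyclobutenones to hydroquinones and quinones (Moore–Liebeskind chemistry). The stereocenters of 14 and 16 are destroyed on aromatization, so none has to be controlled. The step needs electrocyclization to win over lactonization of the ketene by the hydroxyl group (secured by outward rotation of the donor OH) and enolization to win over loss of methanol from 16 (favoured by the aromatization energy); the substitution pattern is fixed by the regiochemistry of step 7.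

Step 9
Reactants: 18 bis-carbamate quinone (full name in step 8)
Product: 19 2,5-dimethoxy-3-(1H-indol-3-yl)-6-[2-(2-methylbut-3-en-2-yl)-1H-indol-3-yl]cyclohexa-2,5-diene-1,4-dione
Conditions: K2CO3 (0.5 equiv), dry MeOH/THF (2:1), rt, argon; pH 7 buffer work-up
Reagents that add atoms: none
Why: Methoxide formed from K2CO3 in methanol should cleave both indole carbamates by acyl transfer to methanol (base-mediated N-Boc removal from acyl-conjugated indoles), exchange at the methoxyquinone carbons is degenerate in methanol, and no acid touches the 1,1-dimethylallyl group.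

## Compound list

1 | 2-methylaniline | Cc1ccccc1N | starting material
2 | 2-methyl-N-(trimethylsilyl)aniline | Cc1ccccc1N[Si](C)(C)C | intermediate
3 | methyl 2,2-dimethylbut-3-enoate | COC(=O)C(C)(C)C=C | starting material
4 | 2-(2-methylbut-3-en-2-yl)-1H-indole | C=CC(C)(C)c1cc2ccccc2[nH]1 | intermediate
5 | 3,4-dichlorocyclobut-3-ene-1,2-dione | ClC1=C(Cl)C(=O)C1=O | starting material
6 | 3-chloro-4-[2-(2-methylbut-3-en-2-yl)-1H-indol-3-yl]cyclobut-3-ene-1,2-dione | C=CC(C)(C)c1[nH]c2ccccc2c1C1=C(Cl)C(=O)C1=O | intermediate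
7 | 3-methoxy-4-[2-(2-methylbut-3-en-2-yl)-1H-indol-3-yl]cyclobut-3-ene-1,2-dione | C=CC(C)(C)c1[nH]c2ccccc2c1C1=C(OC)C(=O)C1=O | intermediate
8 | tert-butyl 3-(2-methoxy-3,4-dioxocyclobut-1-en-1-yl)-2-(2-methylbut-3-en-2-yl)-1H-indole-1-carboxylate | C=CC(C)(C)c1n(C(=O)OC(C)(C)C)c2ccccc2c1C1=C(OC)C(=O)C1=O | intermediate
9 | tert-butyl 3-formyl-1H-indole-1-carboxylate | O=Cc1cn(C(=O)OC(C)(C)C)c2ccccc12 | starting material
10 | tert-butyl 3-(2-methoxyethenyl)-1H-indole-1-carboxylate (E/Z mixture) | COC=Cc1cn(C(=O)OC(C)(C)C)c2ccccc12 | intermediate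
11 | tert-butyl 3-(1,2-dibromo-2-methoxyethyl)-1H-indole-1-carboxylate (diastereomer mixture) | COC(Br)C(Br)c1cn(C(=O)OC(C)(C)C)c2ccccc12 | intermediate
12 | tert-butyl 3-[(Z)-1-bromo-2-methoxyethenyl]-1H-indole-1-carboxylate | CO/C=C(\Br)c1cn(C(=O)OC(C)(C)C)c2ccccc12 | intermediate
13 | tert-butyl 3-[(E)-1-lithio-2-methoxyethenyl]-1H-indole-1-carboxylate (lithium cis to methoxy) | CO/C=C(\[Li])c1cn(C(=O)OC(C)(C)C)c2ccccc12 | intermediate
14 | racemic tert-butyl 3-{3-[(Z)-1-(1-(tert-butoxycarbonyl)-1H-indol-3-yl)-2-methoxyethenyl]-3-hydroxy-2-methoxy-4-oxocyclobut-1-en-1-yl}-2-(2-methylbut-3-en-2-yl)-1H-indole-1-carboxylate | COC1=C(c2c(C(C)(C)C=C)n(C(=O)OC(C)(C)C)c3ccccc23)C(=O)C1(O)/C(=C\OC)c1cn(C(=O)OC(C)(C)C)c2ccccc12 | intermediate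
15 | tert-butyl 3-[(3Z,5Z)-5-(1-(tert-butoxycarbonyl)-1H-indol-3-yl)-4-hydroxy-3,6-dimethoxy-1-oxohexa-1,3,5-trien-2-yl]-2-(2-methylbut-3-en-2-yl)-1H-indole-1-carboxylate (dienylketene) | O=C=C(c1c(C(C)(C)C=C)n(C(=O)OC(C)(C)C)c2ccccc12)/C(OC)=C(O)\C(=C/OC)c1cn(C(=O)OC(C)(C)C)c2ccccc12 | intermediate
16 | racemic tert-butyl 3-[3-(1-(tert-butoxycarbonyl)-1H-indol-3-yl)-4-hydroxy-2,5-dimethoxy-6-oxocyclohexa-3,5-dien-1-yl... written as the cyclohexa-2,4-dienone: 4-hydroxy-3,6-dimethoxy-5-(1-Boc-indol-3-yl)-2-[1-Boc-2-(2-methylbut-3-en-2-yl)indol-3-yl]cyclohexa-2,4-dien-1-one | O=C1C(c2c(C(C)(C)C=C)n(C(=O)OC(C)(C)C)c3ccccc23)=C(OC)C(O)=C(c2cn(C(=O)OC(C)(C)C)c3ccccc23)C1OC | intermediate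
17 | tert-butyl 3-[4-(1-(tert-butoxycarbonyl)-1H-indol-3-yl)-3,6-dihydroxy-2,5-dimethoxyphenyl]-2-(2-methylbut-3-en-2-yl)-1H-indole-1-carboxylate (hydroquinone) | COc1c(O)c(-c2c(C(C)(C)C=C)n(C(=O)OC(C)(C)C)c3ccccc23)c(OC)c(O)c1-c1cn(C(=O)OC(C)(C)C)c2ccccc12 | intermediate
18 | tert-butyl 3-[4-(1-(tert-butoxycarbonyl)-1H-indol-3-yl)-2,5-dimethoxy-3,6-dioxocyclohexa-1,4-dien-1-yl]-2-(2-methylbut-3-en-2-yl)-1H-indole-1-carboxylate | COC1=C(c2cn(C(=O)OC(C)(C)C)c3ccccc23)C(=O)C(OC)=C(c2c(C(C)(C)C=C)n(C(=O)OC(C)(C)C)c3ccccc23)C1=O | intermediate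
19 | 2,5-dimethoxy-3-(1H-indol-3-yl)-6-[2-(2-methylbut-3-en-2-yl)-1H-indol-3-yl]cyclohexa-2,5-diene-1,4-dione | C=CC(C)(C)c1[nH]c2ccccc2c1C1=C(OC)C(=O)C(c2c[nH]c3ccccc23)=C(OC)C1=O | target

## Count and risks

Total step count: 9. Longest linear sequence: 7 steps (steps 1, 2, 3, 4, 7, 8, 9); the second branch (steps 5 and 6) joins at step 7.

**Step 8 (key step).** What may go wrong: dienone 16 may lose methanol by 1,4-elimination faster than it enolizes, or the ketene may be captured by the hydroxyl group to give a furanone. Fallback: the six-membered ring is taken ready-made. Setting out from indole 4, acid-promoted conjugate addition (AcOH, or HCl in THF) to purchased 2,5-dichloro-1,4-benzoquinone should give 2,5-dichloro-3-[2-(2-methylbut-3-en-2-yl)-1H-indol-3-yl]benzene-1,4-diol F1, which DDQ would oxidise to 2,5-dichloro-3-[2-(2-methylbut-3-en-2-yl)-1H-indol-3-yl]cyclohexa-2,5-diene-1,4-dione F2. A second acid-promoted addition, now of purchased indole at the only free ring carbon, should give 2,5-dichloro-3-(1H-indol-3-yl)-6-[2-(2-methylbut-3-en-2-yl)-1H-indol-3-yl]benzene-1,4-diol F3, oxidised by DDQ to 2,5-dichloro-3-(1H-indol-3-yl)-6-[2-(2-methylbut-3-en-2-yl)-1H-indol-3-yl]cyclohexa-2,5-diene-1,4-dione F4. NaOMe in MeOH would then replace both chlorides by addition–elimination, and the fallback comes back to the route at the target 19.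

**Step 7.** What may go wrong: t-BuLi may attack the carbamate, the lithium species may lose lithium methoxide by β-elimination when lithium and methoxy are trans, or addition may occur at the wrong carbonyl. Fallback: setting out from bromide 12, bromine–magnesium exchange with i-PrMgCl·LiCl (THF, −20 → 0 °C) should give {(Z)-1-[1-(tert-butoxycarbonyl)-1H-indol-3-yl]-2-methoxyethenyl}magnesium chloride F5 (magnesium cis to methoxy). This species is less basic, attacks carbamates slowly and is far less prone to alkoxide loss. Its addition to 8 at −78 °C (LaCl3·2LiCl as promoter if needed) and an aqueous NH4Cl quench would come back to the route at carbinol 14.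

**Step 6.** What may go wrong: hydrogen bromide may be lost in the wrong direction, the indole ring may be brominated, or the isomer with bromine trans to methoxy may form. Fallback: setting out from enol ether 10, NBS in MeOH at −20 °C should give the bromoacetal tert-butyl 3-(1-bromo-2,2-dimethoxyethyl)-1H-indole-1-carboxylate F6 by bromo-methoxylation. Elimination of methanol with Me3SiOTf and i-Pr2NEt in CH2Cl2 (acetal-to-enol-ether conversion) would come back to the route at bromide 12.

## Further compounds

F1 | step 8 | 2,5-dichloro-3-[2-(2-methylbut-3-en-2-yl)-1H-indol-3-yl]benzene-1,4-diol | C=CC(C)(C)c1[nH]c2ccccc2c1-c1c(O)c(Cl)cc(O)c1Cl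
F2 | step 8 | 2,5-dichloro-3-[2-(2-methylbut-3-en-2-yl)-1H-indol-3-yl]cyclohexa-2,5-diene-1,4-dione | C=CC(C)(C)c1[nH]c2ccccc2c1C1=C(Cl)C(=O)C=C(Cl)C1=O
F3 | step 8 | 2,5-dichloro-3-(1H-indol-3-yl)-6-[2-(2-methylbut-3-en-2-yl)-1H-indol-3-yl]benzene-1,4-diol | C=CC(C)(C)c1[nH]c2ccccc2c1-c1c(O)c(Cl)c(-c2c[nH]c3ccccc23)c(O)c1Cl
F4 | step 8 | 2,5-dichloro-3-(1H-indol-3-yl)-6-[2-(2-methylbut-3-en-2-yl)-1H-indol-3-yl]cyclohexa-2,5-diene-1,4-dione | C=CC(C)(C)c1[nH]c2ccccc2c1C1=C(Cl)C(=O)C(c2c[nH]c3ccccc23)=C(Cl)C1=O
F5 | step 7 | {(Z)-1-[1-(tert-butoxycarbonyl)-1H-indol-3-yl]-2-methoxyethenyl}magnesium chloride (magnesium cis to methoxy) | CO/C=C(\[Mg]Cl)c1cn(C(=O)OC(C)(C)C)c2ccccc12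
F6 | step 6 | tert-butyl 3-(1-bromo-2,2-dimethoxyethyl)-1H-indole-1-carboxylate | COC(OC)C(Br)c1cn(C(=O)OC(C)(C)C)c2ccccc12
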